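**Plan**

1. The target is two 7,8,4'-trihydroxyflavan-3-ol units joined by a C4–O–C4 ether: unit A is 2R,3R,4R (2,3-cis-3,4-cis) and unit B is 2S,3R,4R (2,3-trans-3,4-cis).
2. In each unit O1–C2 is a benzylic aryl ether beside the C3 carbinol, so each pyran ring (ring C) can be cut at O1–C2 back to a ring A phenol and a C2–C3 epoxide; after removal of benzyl ethers and pivalates these two cuts come first.
3. The cis epoxide (unit A) and trans epoxide (unit B) go back to a Z and an E alkene; the E alkene is cut at C2–ring B (Heck), the Z alkene goes back to an alkyne, the ether is cut at O–C4 of unit B (allylic etherification) and the propargylic alcohol at C4–C3 of unit A (alkynylation).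
4. Forward, the chain is joined as aldehyde + alkyne, then alcohol + cinnamyl carbonate; semihydrogenation, cis epoxidation, Heck arylation and trans epoxidation follow; both rings C then close in one step and deprotection ends the route.
5. C4 of unit A comes from BINOL–titanium alkynylation, C4 of unit B from the iridium catalyst, C3 of each unit from reagent-controlled epoxidation, and C2 of each unit from inversion during epoxide opening, so the Z alkene gives the 2,3-cis ring and the E alkene the 2,3-trans ring.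

Key step: step 16

**Conventions**

- Flavan numbering is used (O1, C2, C3, C4, C4a–C8a; ring C is the pyran ring).
- ArA = 3,4-bis(benzyloxy)-2-(triisopropylsilyloxy)phenyl; ArA(OH) = 3,4-bis(benzyloxy)-2-hydroxyphenyl; ArB = 4-(pivaloyloxy)phenyl.
- L = (Sa,Sc,Sc)-O,O'-(1,1'-binaphthalene-2,2'-diyl) N,N-bis[1-(2-methoxyphenyl)ethyl]phosphoramidite.
- (S,S)-(salen)MnCl = chloro[(S,S)-N,N'-bis(3,5-di-tert-butylsalicylidene)cyclohexane-1,2-diaminato]manganese.
- Shi ketone = 1,2:4,5-di-O-isopropylidene-β-D-erythro-2,3-hexodiulo-2,6-pyranose (from D-fructose).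

Assumption: the sense of induction of (S)-BINOL/Ti(OiPr)4, of [Ir(cod)Cl]2/L, of (S,S)-(salen)MnCl and of the Shi ketone is taken from the parent benzaldehyde, cinnamyl carbonate, cis-β-methylstyrene and trans-β-methylstyrene cases; if one proves opposite on these substrates the antipodal ligand or catalyst would be used in that step.

Assumption: in step 16 the trans epoxide (unit B) is taken to close first, so intermediate 23 is drawn with ring C of unit B closed.

**Route**

Step 1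
Reactants: 1 2,3,4-trihydroxybenzaldehyde
Product: 2 3,4-bis(benzyloxy)-2-hydroxybenzaldehyde
Conditions: BnBr (2.1 equiv), K2CO3 (2.1 equiv), DMF, 0 °C to rt
Reagents that add atoms: benzyl bromide, BrCc1ccccc1
Why: Williamson etherification in which the 2-OH, held in a hydrogen bond to the aldehyde, is the least nucleophilic oxygen, so two equivalents of benzyl bromide should go to O-4 and O-3.

Step 2
Reactants: 2 3,4-bis(benzyloxy)-2-hydroxybenzaldehyde
Product: 3 3,4-bis(benzyloxy)-2-(triisopropylsilyloxy)benzaldehyde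
Conditions: i-Pr3SiOTf, 2,6-lutidine, CH2Cl2, 0 °C
Reagents that add atoms: triisopropylsilyl trifluoromethanesulfonate, CC(C)[Si](OS(=O)(=O)C(F)(F)F)(C(C)C)C(C)C
Why: Silylation of the remaining hindered phenol gives a bulky silyl ether that should resist base, organometallic reagents and O-to-O migration yet fall to fluoride at the end.

Step 3
Reactants: 3 3,4-bis(benzyloxy)-2-(triisopropylsilyloxy)benzaldehyde; 4 ethyl (triphenylphosphoranylidene)acetate
Product: 5 ethyl (E)-3-ArA-acrylate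
Conditions: PhMe, 80 °C
Reagents that add atoms: none
Why: Wittig olefination with a stabilised ylide, which with aromatic aldehydes should give the E enoate almost exclusively.

Step 4
Reactants: 5 ethyl (E)-3-ArA-acrylate
Product: 6 (E)-3-ArA-prop-2-en-1-ol
Conditions: i-Bu2AlH (2.2 equiv), CH2Cl2, −78 °C; aq. KNaC4H4O6
Reagents that add atoms: none
Why: Reduction of the conjugated ester by i-Bu2AlH at low temperature should stop cleanly at the allylic alcohol by 1,2-hydride delivery.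

Step 5
Reactants: 6 (E)-3-ArA-prop-2-en-1-ol
Product: 7 tert-butyl (E)-3-ArA-prop-2-en-1-yl carbonate
Conditions: Boc2O, DMAP (cat.), CH2Cl2, 0 °C to rt
Reagents that add atoms: di-tert-butyl dicarbonate, CC(C)(C)OC(=O)OC(=O)OC(C)(C)C
Why: DMAP-catalysed acylation of the primary alcohol gives the tert-butyl carbonate, a leaving group for allyliridium formation that releases only a non-nucleophilic tert-butoxide.

Step 6
Reactants: 8 4-iodophenol
Product: 9 4-iodophenyl pivalate
Conditions: t-BuCOCl, Et3N, DMAP (cat.), CH2Cl2, 0 °C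
Reagents that add atoms: pivaloyl chloride, CC(C)(C)C(Cl)=O
Why: Acylation of the phenol installs an ester that makes ring B electron-poor enough to disfavour a benzylic cation at C2 later and is hindered enough to survive mild base and buffered fluoride.

Step 7
Reactants: 9 4-iodophenyl pivalate; 10 trimethylsilylacetylene
Product: 11 4-[(trimethylsilyl)ethynyl]phenyl pivalate
Conditions: PdCl2(PPh3)2 (2 mol%), CuI (4 mol%), Et3N, THF, rt
Reagents that add atoms: none
Why: Sonogashira coupling of an aryl iodide with a terminal alkyne proceeds at room temperature and leaves the aryl ester alone.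

Step 8
Reactants: 11 4-[(trimethylsilyl)ethynyl]phenyl pivalate
Product: 12 4-ethynylphenyl pivalate
Conditions: Bu4NF, AcOH, THF, 0 °C
Reagents that add atoms: none
Why: Fluoride-induced cleavage of the alkynyl C–Si bond, buffered with acetic acid so that the aryl pivalate is not touched.

Step 9
Reactants: 12 4-ethynylphenyl pivalate; 3 3,4-bis(benzyloxy)-2-(triisopropylsilyloxy)benzaldehyde
Product: 14 (S)-1-ArA-3-ArB-prop-2-yn-1-ol, via alkynylzinc 13 (not isolated)
Conditions: ZnEt2, PhMe, reflux; then (S)-BINOL (20 mol%), Ti(OiPr)4 (50 mol%), 3, CH2Cl2, rt; aq. NH4Cl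
Reagents that add atoms: none
Why: Catalytic asymmetric alkynylation in which the alkynylzinc adds to the aldehyde within a BINOL–titanium complex, the (S)-ligand directing attack to the face that gives the S carbinol (the future C4 of unit A).

Step 10
Reactants: 14 (S)-1-ArA-3-ArB-prop-2-yn-1-ol; 7 tert-butyl (E)-3-ArA-prop-2-en-1-yl carbonate
Product: 17 (S)-1-ArA-3-ArB-prop-2-yn-1-yl (S)-1-ArA-prop-2-en-1-yl ether, via lithium alkoxide 15 (not isolated), via copper alkoxide 16 (not isolated)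
Conditions: LiN(SiMe3)2, THF, −78 °C; CuI, −78 to 0 °C; then 7, [Ir(cod)Cl]2 (2 mol%), L (4 mol%, pre-activated with n-PrNH2), THF, rt
Reagents that add atoms: none
Why: Iridium-catalysed asymmetric allylic etherification in which the copper alkoxide attacks the aryl-substituted terminus of the allyliridium complex from the face fixed by the phosphoramidite, giving the branched ether with S configuration at the new centre (the future C4 of unit B) while the carbinol centre of 14 is carried over unchanged.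

Step 11
Reactants: 17 (S)-1-ArA-3-ArB-prop-2-yn-1-yl (S)-1-ArA-prop-2-en-1-yl ether
Product: 18 (S,Z)-1-ArA-3-ArB-prop-2-en-1-yl (S)-1-ArA-prop-2-en-1-yl ether
Conditions: H2 (1 atm, 1 equiv), Pd/CaCO3 poisoned with Pb(OAc)2, quinoline, EtOAc, rt
Reagents that add atoms: none
Why: Lindlar semihydrogenation delivers hydrogen syn on the poisoned palladium surface to give the Z alkene, and the alkyne should be consumed before the terminal alkene, the benzyl ethers or the allylic ether react if uptake is stopped at one equivalent.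

Step 12
Reactants: 18 (S,Z)-1-ArA-3-ArB-prop-2-en-1-yl (S)-1-ArA-prop-2-en-1-yl ether
Product: 19 (R)-ArA[(2S,3S)-3-ArB-oxiran-2-yl]methyl (S)-1-ArA-prop-2-en-1-yl ether (cis epoxide)
Conditions: (S,S)-(salen)MnCl (5 mol%), NaOCl (aq., pH 11.3), 4-phenylpyridine N-oxide, CH2Cl2, 0 °C
Reagents that add atoms: sodium hypochlorite, [Na+].[O-]Cl
Why: Jacobsen–Katsuki epoxidation in which the manganese-oxo salen species transfers oxygen side-on to the conjugated cis alkene, the (S,S) ligand choosing the face that puts the oxygen erythro to the C4 ether (2S,3S cis epoxide), while the unconjugated terminal alkene reacts far more slowly.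

Step 13
Reactants: 19 (R)-ArA[(2S,3S)-3-ArB-oxiran-2-yl]methyl (S)-1-ArA-prop-2-en-1-yl ether; 9 4-iodophenyl pivalate
Product: 20 (R)-ArA[(2S,3S)-3-ArB-oxiran-2-yl]methyl (S,E)-1-ArA-3-ArB-prop-2-en-1-yl ether
Conditions: Pd(OAc)2 (10 mol%), Bu4NCl, NaHCO3, DMF, 60 °C
Reagents that add atoms: none
Why: Mizoroki–Heck arylation under ligand-free phase-transfer conditions, in which arylpalladium adds to the terminal carbon of the only alkene and syn β-hydride elimination towards the new benzylic CH2 gives the conjugated E alkene, the cis epoxide being left alone by the weak base.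

Step 14
Reactants: 20 (R)-ArA[(2S,3S)-3-ArB-oxiran-2-yl]methyl (S,E)-1-ArA-3-ArB-prop-2-en-1-yl ether
Product: 21 (R)-ArA[(2S,3S)-3-ArB-oxiran-2-yl]methyl (R)-ArA[(2S,3R)-3-ArB-oxiran-2-yl]methyl ether (cis epoxide in unit A; trans epoxide in unit B)
Conditions: Shi ketone (30 mol%), KHSO5 (as 2KHSO5·KHSO4·K2SO4), K2CO3, Bu4NHSO4, MeCN–CH2(OMe)2–aq. Na2B4O7 buffer, 0 °C
Reagents that add atoms: potassium peroxymonosulfate, [K+].[O-]S(=O)(=O)OO
Why: Shi epoxidation in which the chiral dioxirane formed from the ketone adds oxygen to the E alkene through a concerted spiro transition state, giving the trans (2S,3R) epoxide with the oxygen again erythro to the C4 ether.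

Step 15
Reactants: 21 bis-silyl diepoxide
Product: 22 (R)-ArA(OH)[(2S,3S)-3-ArB-oxiran-2-yl]methyl (R)-ArA(OH)[(2S,3R)-3-ArB-oxiran-2-yl]methyl ether (bis-phenol diepoxide)
Conditions: Bu4NF, AcOH (1:1), THF, 0 °C; used at once
Reagents that add atoms: none
Why: Fluoride cleavage of the two aryl silyl ethers, buffered with acetic acid so that the liberated phenols stay protonated and neither the pivalates nor the epoxides are attacked.

Step 16
Reactants: 22 bis-phenol diepoxide
Product: 24 (2R,3R,4R)-7,8-bis(benzyloxy)-3-hydroxy-2-ArB-chroman-4-yl (2S,3R,4R)-7,8-bis(benzyloxy)-3-hydroxy-2-ArB-chroman-4-yl ether, via monocyclised phenol 23 (not isolated)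
Conditions: (+)-camphor-10-sulfonic acid (0.2 equiv), CH2Cl2, −20 to 0 °C
Reagents that add atoms: none
Why: The sulfonic acid activates each aryl epoxide by hydrogen bonding or protonation, and the ortho phenol of the neighbouring ring A attacks the benzylic epoxide carbon (C2) from the side opposite the breaking C–O bond in an SN2-like opening; the closest known reaction is the acid-mediated cyclisation of 2-hydroxyaryl epoxides to flavan-3-ols. Both pyran rings (ring C of unit B, then ring C of unit A) close in the 6-endo-tet mode, one after the other, through monocyclised phenol 23. C2 of unit B is set by inversion at the benzylic carbon of the trans epoxide (2S, 2,3-trans ring) and C2 of unit A by inversion at the cis epoxide (2R, 2,3-cis ring), while C3 keeps the epoxide oxygen as its hydroxyl and C4 is untouched. The step needs 6-endo attack at C2 over 5-exo attack at C3, which the aryl group secures by carrying the developing positive charge at C2, whereas C3 sits next to the inductively deactivating C4 ether. It also needs clean inversion, which the electron-poor pivaloyloxy group on ring B secures by making a free benzylic cation unfavourable, and it needs the acid-labile C4–O–C4 ether to survive, for which only a catalytic amount of acid is used at low temperature so that the strained epoxides react first.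

Step 17
Reactants: 24 tetrabenzyl ether bis(pivalate) of the target
Product: 25 (2R,3R,4R)-7,8-bis(benzyloxy)-3-hydroxy-2-(4-hydroxyphenyl)chroman-4-yl (2S,3R,4R)-7,8-bis(benzyloxy)-3-hydroxy-2-(4-hydroxyphenyl)chroman-4-yl ether
Conditions: i-Bu2AlH (excess), CH2Cl2, −78 °C; aq. KNaC4H4O6
Reagents that add atoms: none
Why: Reductive cleavage of the two aryl pivalates by i-Bu2AlH at low temperature is a non-basic method that avoids phenoxide formation para to C2 and leaves the benzyl ethers and the C4–O–C4 ether alone.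

Step 18
Reactants: 25 tetrabenzyl ether
Product: 26 (2R,3R,4R)-2-(4-hydroxyphenyl)-4-{[(2S,3R,4R)-3,7,8-trihydroxy-2-(4-hydroxyphenyl)chroman-4-yl]oxy}chromane-3,7,8-triol
Conditions: H2 (1 atm), Pd(OH)2/C, EtOAc–MeOH, rt
Reagents that add atoms: none
Why: Catalytic hydrogenolysis cleaves the four aryl benzyl ethers much faster than the hindered secondary benzylic C–O bonds at C2 and C4, so stopping when four equivalents of hydrogen are taken up should give the free polyphenol.

**Compound list**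

1 | 2,3,4-trihydroxybenzaldehyde | O=Cc1ccc(O)c(O)c1O | starting material
2 | 3,4-bis(benzyloxy)-2-hydroxybenzaldehyde | O=Cc1ccc(OCc2ccccc2)c(OCc2ccccc2)c1O | intermediate
3 | 3,4-bis(benzyloxy)-2-(triisopropylsilyloxy)benzaldehyde | O=Cc1ccc(OCc2ccccc2)c(OCc2ccccc2)c1O[Si](C(C)C)(C(C)C)C(C)C | intermediate
4 | ethyl (triphenylphosphoranylidene)acetate | CCOC(=O)C=P(c1ccccc1)(c1ccccc1)c1ccccc1 | starting material
5 | ethyl (E)-3-ArA-acrylate | CCOC(=O)/C=C/c1ccc(OCc2ccccc2)c(OCc2ccccc2)c1O[Si](C(C)C)(C(C)C)C(C)C | intermediate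
6 | (E)-3-ArA-prop-2-en-1-ol | OC/C=C/c1ccc(OCc2ccccc2)c(OCc2ccccc2)c1O[Si](C(C)C)(C(C)C)C(C)C | intermediate
7 | tert-butyl (E)-3-ArA-prop-2-en-1-yl carbonate | CC(C)(C)OC(=O)OC/C=C/c1ccc(OCc2ccccc2)c(OCc2ccccc2)c1O[Si](C(C)C)(C(C)C)C(C)C | intermediate
8 | 4-iodophenol | Oc1ccc(I)cc1 | starting material
9 | 4-iodophenyl pivalate | CC(C)(C)C(=O)Oc1ccc(I)cc1 | intermediate
10 | trimethylsilylacetylene | C#C[Si](C)(C)C | starting material
11 | 4-[(trimethylsilyl)ethynyl]phenyl pivalate | CC(C)(C)C(=O)Oc1ccc(C#C[Si](C)(C)C)cc1 | intermediate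
12 | 4-ethynylphenyl pivalate | CC(C)(C)C(=O)Oc1ccc(C#C)cc1 | intermediate
13 | ethyl{[4-(pivaloyloxy)phenyl]ethynyl}zinc | CC[Zn]C#Cc1ccc(OC(=O)C(C)(C)C)cc1 | intermediate (not isolated)
14 | (S)-1-ArA-3-ArB-prop-2-yn-1-ol | CC(C)(C)C(=O)Oc1ccc(C#C[C@H](O)c2ccc(OCc3ccccc3)c(OCc3ccccc3)c2O[Si](C(C)C)(C(C)C)C(C)C)cc1 | intermediate
15 | lithium alkoxide of 14 | CC(C)(C)C(=O)Oc1ccc(C#C[C@H]([O-])c2ccc(OCc3ccccc3)c(OCc3ccccc3)c2O[Si](C(C)C)(C(C)C)C(C)C)cc1.[Li+] | intermediate (not isolated)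
16 | copper alkoxide of 14 (monovalent copper) | CC(C)(C)C(=O)Oc1ccc(C#C[C@H](O[Cu])c2ccc(OCc3ccccc3)c(OCc3ccccc3)c2O[Si](C(C)C)(C(C)C)C(C)C)cc1 | intermediate (not isolated)
17 | (S)-1-ArA-3-ArB-prop-2-yn-1-yl (S)-1-ArA-prop-2-en-1-yl ether | CC(C)(C)C(=O)Oc1ccc(C#C[C@@H](c2ccc(OCc3ccccc3)c(OCc3ccccc3)c2O[Si](C(C)C)(C(C)C)C(C)C)O[C@H](c2ccc(OCc3ccccc3)c(OCc3ccccc3)c2O[Si](C(C)C)(C(C)C)C(C)C)C=C)cc1 | intermediate
18 | (S,Z)-1-ArA-3-ArB-prop-2-en-1-yl (S)-1-ArA-prop-2-en-1-yl ether | CC(C)(C)C(=O)Oc1ccc(/C=C\[C@@H](c2ccc(OCc3ccccc3)c(OCc3ccccc3)c2O[Si](C(C)C)(C(C)C)C(C)C)O[C@H](c2ccc(OCc3ccccc3)c(OCc3ccccc3)c2O[Si](C(C)C)(C(C)C)C(C)C)C=C)cc1 | intermediate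
19 | (R)-ArA[(2S,3S)-3-ArB-oxiran-2-yl]methyl (S)-1-ArA-prop-2-en-1-yl ether (cis epoxide) | CC(C)(C)C(=O)Oc1ccc([C@@H]2O[C@@H]2[C@@H](c2ccc(OCc3ccccc3)c(OCc3ccccc3)c2O[Si](C(C)C)(C(C)C)C(C)C)O[C@H](c2ccc(OCc3ccccc3)c(OCc3ccccc3)c2O[Si](C(C)C)(C(C)C)C(C)C)C=C)cc1 | intermediate
20 | (R)-ArA[(2S,3S)-3-ArB-oxiran-2-yl]methyl (S,E)-1-ArA-3-ArB-prop-2-en-1-yl ether | CC(C)(C)C(=O)Oc1ccc([C@@H]2O[C@@H]2[C@@H](c2ccc(OCc3ccccc3)c(OCc3ccccc3)c2O[Si](C(C)C)(C(C)C)C(C)C)O[C@H](c2ccc(OCc3ccccc3)c(OCc3ccccc3)c2O[Si](C(C)C)(C(C)C)C(C)C)/C=C/c2ccc(OC(=O)C(C)(C)C)cc2)cc1 | intermediate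
21 | (R)-ArA[(2S,3S)-3-ArB-oxiran-2-yl]methyl (R)-ArA[(2S,3R)-3-ArB-oxiran-2-yl]methyl ether (bis-silyl diepoxide) | CC(C)(C)C(=O)Oc1ccc([C@@H]2O[C@@H]2[C@@H](c2ccc(OCc3ccccc3)c(OCc3ccccc3)c2O[Si](C(C)C)(C(C)C)C(C)C)O[C@H](c2ccc(OCc3ccccc3)c(OCc3ccccc3)c2O[Si](C(C)C)(C(C)C)C(C)C)[C@H]2O[C@@H]2c2ccc(OC(=O)C(C)(C)C)cc2)cc1 | intermediate
22 | (R)-ArA(OH)[(2S,3S)-3-ArB-oxiran-2-yl]methyl (R)-ArA(OH)[(2S,3R)-3-ArB-oxiran-2-yl]methyl ether (bis-phenol diepoxide; key-step precursor) | CC(C)(C)C(=O)Oc1ccc([C@@H]2O[C@@H]2[C@@H](c2ccc(OCc3ccccc3)c(OCc3ccccc3)c2O)O[C@H](c2ccc(OCc3ccccc3)c(OCc3ccccc3)c2O)[C@H]2O[C@@H]2c2ccc(OC(=O)C(C)(C)C)cc2)cc1 | intermediate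
23 | monocyclised phenol: (R)-ArA(OH)[(2S,3S)-3-ArB-oxiran-2-yl]methyl ether of (2S,3R,4R)-7,8-bis(benzyloxy)-2-ArB-chromane-3,4-diol at O-4 | CC(C)(C)C(=O)Oc1ccc([C@@H]2O[C@@H]2[C@@H](c2ccc(OCc3ccccc3)c(OCc3ccccc3)c2O)O[C@@H]2c3ccc(OCc4ccccc4)c(OCc4ccccc4)c3O[C@@H](c3ccc(OC(=O)C(C)(C)C)cc3)[C@@H]2O)cc1 | intermediate (not isolated)
24 | (2R,3R,4R)-7,8-bis(benzyloxy)-3-hydroxy-2-ArB-chroman-4-yl (2S,3R,4R)-7,8-bis(benzyloxy)-3-hydroxy-2-ArB-chroman-4-yl ether (key-step product) | CC(C)(C)C(=O)Oc1ccc([C@H]2Oc3c(ccc(OCc4ccccc4)c3OCc4ccccc4)[C@@H](O[C@@H]3c4ccc(OCc5ccccc5)c(OCc5ccccc5)c4O[C@@H](c4ccc(OC(=O)C(C)(C)C)cc4)[C@@H]3O)[C@H]2O)cc1 | intermediate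
25 | (2R,3R,4R)-7,8-bis(benzyloxy)-3-hydroxy-2-(4-hydroxyphenyl)chroman-4-yl (2S,3R,4R)-7,8-bis(benzyloxy)-3-hydroxy-2-(4-hydroxyphenyl)chroman-4-yl ether | Oc1ccc([C@H]2Oc3c(ccc(OCc4ccccc4)c3OCc4ccccc4)[C@@H](O[C@@H]3c4ccc(OCc5ccccc5)c(OCc5ccccc5)c4O[C@@H](c4ccc(O)cc4)[C@@H]3O)[C@H]2O)cc1 | intermediate
26 | (2R,3R,4R)-2-(4-hydroxyphenyl)-4-{[(2S,3R,4R)-3,7,8-trihydroxy-2-(4-hydroxyphenyl)chroman-4-yl]oxy}chromane-3,7,8-triol (CNP0241481.1) | Oc1ccc([C@H]2Oc3c(ccc(O)c3O)[C@@H](O[C@@H]3c4ccc(O)c(O)c4O[C@@H](c4ccc(O)cc4)[C@@H]3O)[C@H]2O)cc1 | target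

**Totals and risks**

Total step count: 18. Longest linear sequence: 14 steps (steps 1–5, then 10–18).

Steps most likely to fail:

1. Step 16 (double ring closure). The acid may ionise the doubly benzylic C4–O–C4 ether, the phenol may attack C3 in the 5-exo mode, or the cis epoxide may open partly through a cation with loss of configuration at C2.
   Fallback: the same two O1–C2 bonds are formed with inversion by Mitsunobu displacement of benzylic hydroxyls, which needs no acid. It sets out from 18. Heck arylation with 9 under the conditions of step 13 gives (S,Z)-1-ArA-3-ArB-prop-2-en-1-yl (S,E)-1-ArA-3-ArB-prop-2-en-1-yl ether F10. Dihydroxylation of both alkenes (OsO4 cat., N-methylmorpholine N-oxide, acetone–water) is syn and should follow the usual preference of OsO4 for the face anti to an allylic ether oxygen, placing each C3 hydroxyl erythro to the C4 ether, to give the bis-silyl tetraol F11. Bu4NF/AcOH frees the bis-phenol tetraol F12. PPh3 and diisopropyl azodicarboxylate (THF, 0 °C) should activate the less hindered benzylic C2 hydroxyls, which the phenols displace with inversion. The route is rejoined at 24.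

2. Step 10 (allylic etherification). The silyl group may migrate from the phenol oxygen to the neighbouring alkoxide, and C–O bond formation between two hindered partners may be slow, giving the linear ether or poor control at the new centre.
   Fallback: the phenol of the nucleophile is carried as a small allyl ether that cannot migrate and is exchanged after the coupling. It sets out from 2. Allyl bromide/K2CO3 gives 2-(allyloxy)-3,4-bis(benzyloxy)benzaldehyde F1. Alkynylation with 12 as in step 9 gives (S)-1-[2-(allyloxy)-3,4-bis(benzyloxy)phenyl]-3-ArB-prop-2-yn-1-ol F2. Coupling with 7 as in step 10 gives (S)-1-[2-(allyloxy)-3,4-bis(benzyloxy)phenyl]-3-ArB-prop-2-yn-1-yl (S)-1-ArA-prop-2-en-1-yl ether F3. Pd(PPh3)4 and morpholine cleave only the aryl allyl ether to give (S)-1-ArA(OH)-3-ArB-prop-2-yn-1-yl (S)-1-ArA-prop-2-en-1-yl ether F4. Silylation (i-Pr3SiOTf, 2,6-lutidine) rejoins the route at 17.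

3. Step 12 (cis epoxidation). Facial selectivity may be poor where the catalyst must override the bias of the allylic stereocentre, and stepwise oxygen transfer may leak some cis alkene into trans epoxide.
   Fallback: the cis epoxide is set by substrate control on a free alcohol before the ether is made. It sets out from 3 and 12. Alkynylation with (R)-BINOL gives (R)-1-ArA-3-ArB-prop-2-yn-1-ol F5. Semihydrogenation as in step 11 gives (R,Z)-1-ArA-3-ArB-prop-2-en-1-ol F6. Hydroxyl-directed epoxidation (mCPBA, NaHCO3, CH2Cl2, 0 °C) is stereospecific and, with allylic 1,3-strain fixing the conformation, should give the threo cis-epoxy alcohol (S)-ArA[(2R,3S)-3-ArB-oxiran-2-yl]methanol F7. Dess–Martin periodinane gives the cis-epoxy ketone ArA (2S,3S)-3-ArB-oxiran-2-yl ketone F8. Chelation-controlled reduction with Zn(BH4)2 (Et2O, −20 °C) should give the erythro cis-epoxy alcohol (R)-ArA[(2R,3S)-3-ArB-oxiran-2-yl]methanol F9. Its copper alkoxide, formed and kept cold, is coupled with 7 as in step 10, and the route is rejoined at 19.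

Further compounds
F1 | step 10 | 2-(allyloxy)-3,4-bis(benzyloxy)benzaldehyde | O=Cc1ccc(OCc2ccccc2)c(OCc2ccccc2)c1OCC=C
F2 | step 10 | (S)-1-[2-(allyloxy)-3,4-bis(benzyloxy)phenyl]-3-ArB-prop-2-yn-1-ol | CC(C)(C)C(=O)Oc1ccc(C#C[C@H](O)c2ccc(OCc3ccccc3)c(OCc3ccccc3)c2OCC=C)cc1
F3 | step 10 | (S)-1-[2-(allyloxy)-3,4-bis(benzyloxy)phenyl]-3-ArB-prop-2-yn-1-yl (S)-1-ArA-prop-2-en-1-yl ether | CC(C)(C)C(=O)Oc1ccc(C#C[C@@H](c2ccc(OCc3ccccc3)c(OCc3ccccc3)c2OCC=C)O[C@H](c2ccc(OCc3ccccc3)c(OCc3ccccc3)c2O[Si](C(C)C)(C(C)C)C(C)C)C=C)cc1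
F4 | step 10 | (S)-1-ArA(OH)-3-ArB-prop-2-yn-1-yl (S)-1-ArA-prop-2-en-1-yl ether | CC(C)(C)C(=O)Oc1ccc(C#C[C@@H](c2ccc(OCc3ccccc3)c(OCc3ccccc3)c2O)O[C@H](c2ccc(OCc3ccccc3)c(OCc3ccccc3)c2O[Si](C(C)C)(C(C)C)C(C)C)C=C)cc1
F5 | step 12 | (R)-1-ArA-3-ArB-prop-2-yn-1-ol | CC(C)(C)C(=O)Oc1ccc(C#C[C@@H](O)c2ccc(OCc3ccccc3)c(OCc3ccccc3)c2O[Si](C(C)C)(C(C)C)C(C)C)cc1
F6 | step 12 | (R,Z)-1-ArA-3-ArB-prop-2-en-1-ol | CC(C)(C)C(=O)Oc1ccc(/C=C\[C@@H](O)c2ccc(OCc3ccccc3)c(OCc3ccccc3)c2O[Si](C(C)C)(C(C)C)C(C)C)cc1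
F7 | step 12 | (S)-ArA[(2R,3S)-3-ArB-oxiran-2-yl]methanol (threo; cis epoxide) | CC(C)(C)C(=O)Oc1ccc([C@@H]2O[C@@H]2[C@@H](O)c2ccc(OCc3ccccc3)c(OCc3ccccc3)c2O[Si](C(C)C)(C(C)C)C(C)C)cc1
F8 | step 12 | ArA (2S,3S)-3-ArB-oxiran-2-yl ketone (cis epoxide) | CC(C)(C)C(=O)Oc1ccc([C@@H]2O[C@@H]2C(=O)c2ccc(OCc3ccccc3)c(OCc3ccccc3)c2O[Si](C(C)C)(C(C)C)C(C)C)cc1
F9 | step 12 | (R)-ArA[(2R,3S)-3-ArB-oxiran-2-yl]methanol (erythro; cis epoxide) | CC(C)(C)C(=O)Oc1ccc([C@@H]2O[C@@H]2[C@H](O)c2ccc(OCc3ccccc3)c(OCc3ccccc3)c2O[Si](C(C)C)(C(C)C)C(C)C)cc1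
F10 | step 16 | (S,Z)-1-ArA-3-ArB-prop-2-en-1-yl (S,E)-1-ArA-3-ArB-prop-2-en-1-yl ether | CC(C)(C)C(=O)Oc1ccc(/C=C\[C@@H](c2ccc(OCc3ccccc3)c(OCc3ccccc3)c2O[Si](C(C)C)(C(C)C)C(C)C)O[C@H](c2ccc(OCc3ccccc3)c(OCc3ccccc3)c2O[Si](C(C)C)(C(C)C)C(C)C)/C=C/c2ccc(OC(=O)C(C)(C)C)cc2)cc1
F11 | step 16 | bis-silyl tetraol from syn dihydroxylation of both alkenes of F10 (erythro diol in the former Z half; threo diol in the former E half; each C3 hydroxyl erythro to the C4 ether) | CC(C)(C)C(=O)Oc1ccc([C@H](O)[C@H](O)[C@@H](c2ccc(OCc3ccccc3)c(OCc3ccccc3)c2O[Si](C(C)C)(C(C)C)C(C)C)O[C@H](c2ccc(OCc3ccccc3)c(OCc3ccccc3)c2O[Si](C(C)C)(C(C)C)C(C)C)[C@@H](O)[C@H](O)c2ccc(OC(=O)C(C)(C)C)cc2)cc1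
F12 | step 16 | bis-phenol tetraol (F11 without the two silyl groups) | CC(C)(C)C(=O)Oc1ccc([C@H](O)[C@H](O)[C@@H](c2ccc(OCc3ccccc3)c(OCc3ccccc3)c2O)O[C@H](c2ccc(OCc3ccccc3)c(OCc3ccccc3)c2O)[C@@H](O)[C@H](O)c2ccc(OC(=O)C(C)(C)C)cc2)cc1
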